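## Retrosynthetic overview

- **Feature:** the pyranone ring C is fused to ring A by the adjacent bonds O1–C8a and C4–C4a. C8a is para to the C6 methyl and C4a has the C5 oxygen as its neighbour, so one O5-polarised aryne (C4a≡C8a) can deliver both bonds at once.
- **End game:** acidic methanolysis removes three aryl MOM ethers and the O3 ketal. Before that, ring C (the only ring formed) is closed by fluoride-triggered annulation of the ring A aryne with the silyl-masked C2 alkoxide of an anti-glycolate aldol ester.
- **The ester:** it is the butane-2,3-diacetal glycolate lactone itself. This one unit controls C2 and C3 in the aldol, masks O3 as an acid-labile ketal, and serves as the acyl leaving group, so neither auxiliary cleavage nor separate O3 protection is needed.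
- **Ring B aldehyde:** 3-bromo-4-hydroxybenzaldehyde is MOM-protected, borylated (Miyaura) and coupled with geranyl bromide (Suzuki–Miyaura).
- **Ring A o-silylaryl triflate:** 2-methylresorcinol bis-MOM ether undergoes sterically governed C–H borylation and oxidation, which places the C8a oxygen para to the methyl. Bromination at one of two equivalent ortho carbons, retro-Brook silyl shift and triflation follow.

Key step: step 14

Assumption: flavonoid numbering is used throughout, and the enolate of the (5S,6S) lactone is taken to react on the face opposite its axial C5 methoxy group, as in its alkylations; if the opposite sense were found, the (R)-chlorodiol would be used instead.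

## Route

Step 1
Reactants: 1 2-methylresorcinol
Product: 2 1,3-bis(methoxymethoxy)-2-methylbenzene
Conditions: NaH, MOMCl, DMF, 0 °C to rt
Reagents that add atoms: chloromethyl methyl ether (MOMCl) COCCl
Why: Williamson-type O-alkylation of the bis-phenoxide by a reactive chloromethyl ether; the two hydroxyls are equivalent, so only one product can form.

Step 2
Reactants: 2 1,3-bis(methoxymethoxy)-2-methylbenzene
Product: 3 2-[3,5-bis(methoxymethoxy)-4-methylphenyl]-4,4,5,5-tetramethyl-1,3,2-dioxaborolane
Conditions: [Ir(OMe)(cod)]2 (cat.), 4,4'-di-tert-butyl-2,2'-bipyridine (cat.), B2pin2, THF, 80 °C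
Reagents that add atoms: bis(pinacolato)diboron CC1(C)OB(OC1(C)C)B1OC(C)(C)C(C)(C)O1
Why: Iridium-catalysed aromatic C–H borylation is governed by sterics, and the carbon para to the methyl is the only C–H of this 1,2,3-trisubstituted arene without an ortho substituent, so no differentiation of phenols is needed.

Step 3
Reactants: 3 the arylboronate
Product: 4 3,5-bis(methoxymethoxy)-4-methylphenol
Conditions: 30% aq H2O2, NaOH, THF, 0 °C; aq NH4Cl
Reagents that add atoms: hydrogen peroxide OO
Why: Basic peroxide oxidation of an arylboronate (1,2-shift of aryl from boron to oxygen) is ipso-specific, and the basic medium leaves the MOM ethers intact.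

Step 4
Reactants: 4 3,5-bis(methoxymethoxy)-4-methylphenol
Product: 5 2-bromo-3,5-bis(methoxymethoxy)-4-methylphenol
Conditions: NBS (1 equiv), CH2Cl2, −78 to 0 °C
Reagents that add atoms: N-bromosuccinimide O=C1CCC(=O)N1Br
Why: Electrophilic aromatic bromination of a strongly activated phenol whose only two free ring carbons are ortho to OH and equivalent by symmetry, so one equivalent of NBS at low temperature should give a single monobromide.

Step 5
Reactants: 5 2-bromo-3,5-bis(methoxymethoxy)-4-methylphenol
Product: 8 3,5-bis(methoxymethoxy)-4-methyl-2-(trimethylsilyl)phenyl trifluoromethanesulfonate, via aryl trimethylsilyl ether 6 (not isolated), via lithium 2-silylphenolate 7 (not isolated)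
Conditions: HMDS, THF, 70 °C, then evaporate; n-BuLi, THF, −90 °C; Tf2O, −90 to −70 °C
Reagents that add atoms: hexamethyldisilazane C[Si](C)(C)N[Si](C)(C)C; trifluoromethanesulfonic anhydride O=S(=O)(OS(=O)(=O)C(F)(F)F)C(F)(F)F
Why: O-silylation, bromine–lithium exchange and retro-Brook 1,3-shift of silicon from oxygen to the lithiated carbon give phenolate 7, which Tf2O traps; this is the standard sequence from 3-alkoxy-2-bromophenols to o-silylaryl triflates.

Step 6
Reactants: 9 3-bromo-4-hydroxybenzaldehyde
Product: 10 3-bromo-4-(methoxymethoxy)benzaldehyde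
Conditions: K2CO3, MOMCl, DMF, 0 °C to rt
Reagents that add atoms: chloromethyl methyl ether (MOMCl) COCCl
Why: O-alkylation of an acidic para-formylphenol under mild carbonate conditions that touch neither the aldehyde nor the aryl bromide.

Step 7
Reactants: 10 3-bromo-4-(methoxymethoxy)benzaldehyde
Product: 11 4-(methoxymethoxy)-3-(4,4,5,5-tetramethyl-1,3,2-dioxaborolan-2-yl)benzaldehyde
Conditions: B2pin2, Pd(dppf)Cl2 (cat.), KOAc, 1,4-dioxane, 85 °C
Reagents that add atoms: bis(pinacolato)diboron CC1(C)OB(OC1(C)C)B1OC(C)(C)C(C)(C)O1
Why: Miyaura borylation tolerates aldehydes and MOM ethers, and KOAc is too weak a base to start biaryl coupling.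

Step 8
Reactants: 11 the formyl arylboronate, 12 geranyl bromide
Product: 13 3-[(2E)-3,7-dimethylocta-2,6-dien-1-yl]-4-(methoxymethoxy)benzaldehyde
Conditions: Pd(dppf)Cl2 (cat.), Cs2CO3, THF–H2O, 50 °C
Reagents that add atoms: none
Why: Suzuki–Miyaura coupling of an arylboronate with an allylic bromide runs through a pi-allylpalladium species that delivers the aryl group to the unsubstituted terminus, which should give the linear E-geranyl arene without any organometallic that would add to the aldehyde.

Step 9
Reactants: 14 (S)-3-chloropropane-1,2-diol, 15 butane-2,3-dione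
Product: 16 (2S,3S,5S)-5-(chloromethyl)-2,3-dimethoxy-2,3-dimethyl-1,4-dioxane
Conditions: HC(OMe)3, camphorsulfonic acid (cat.), MeOH, reflux
Reagents that add atoms: trimethyl orthoformate COC(OC)OC (methoxy groups, exchanging with the methanol solvent CO)
Why: Acid-catalysed butane-2,3-diacetal formation is under thermodynamic control, with both methoxy groups axial (anomeric effect) and the chloromethyl group equatorial, so the single stereocentre of 14 fixes both new acetal centres as S.

Step 10
Reactants: 16 the chloromethyl dioxane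
Product: 17 (2S,3S)-2,3-dimethoxy-2,3-dimethyl-5-methylidene-1,4-dioxane
Conditions: KOt-Bu, THF, reflux
Reagents that add atoms: none
Why: E2 dehydrochlorination to the exocyclic enol ether erases the original carbinol centre while the two acetal centres keep the stereochemical information.

Step 11
Reactants: 17 the exocyclic enol ether
Product: 18 (5S,6S)-5,6-dimethoxy-5,6-dimethyl-1,4-dioxan-2-one
Conditions: O3, CH2Cl2, −78 °C; Me2S, −78 °C to rt
Reagents that add atoms: ozone [O-][O+]=O
Why: Ozonolysis of the electron-rich 1,1-disubstituted enol ether cleaves C=CH2 to the lactone carbonyl and does not touch the acetal centres.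

Step 12
Reactants: 18 the glycolate lactone, 13 the geranylated aldehyde
Product: 20 (3R,5S,6S)-3-[(R)-{3-[(2E)-3,7-dimethylocta-2,6-dien-1-yl]-4-(methoxymethoxy)phenyl}(hydroxy)methyl]-5,6-dimethoxy-5,6-dimethyl-1,4-dioxan-2-one, via lithium enolate 19 (not isolated)
Conditions: LiN(SiMe3)2, THF, −78 °C; 13, −78 °C, short contact; AcOH, −78 °C
Reagents that add atoms: none
Why: Lithium enolate aldol addition of the diacetal-protected glycolate lactone is a known anti-selective reaction with aromatic aldehydes: the ring-locked E enolate 19 reacts through a Zimmerman–Traxler chair (anti, setting the carbinol carbon, flavonoid C2, as R) on the face opposite the axial methoxy group at C5 of the dioxanone (setting the alpha carbon, flavonoid C3, as R), and the Lewis-acid-free medium spares the MOM ether and the geranyl chain.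

Step 13
Reactants: 20 the anti aldol lactone
Product: 21 O-trimethylsilyl ether of 20
Conditions: 1-(trimethylsilyl)imidazole, CH2Cl2, 0 °C to rt
Reagents that add atoms: 1-(trimethylsilyl)imidazole C[Si](C)(C)n1ccnc1
Why: Neutral silylation of a secondary alcohol replaces the only O–H of the molecule by a fluoride-labile group without any base strong enough to start a retro-aldol reaction.

Step 14
Reactants: 21 the silyl-masked hydroxy lactone, 8 the ring A o-silylaryl triflate
Product: 25 (2R,3R)-2-{3-[(2E)-3,7-dimethylocta-2,6-dien-1-yl]-4-(methoxymethoxy)phenyl}-3-{[(2S)-2-methoxy-3-oxobutan-2-yl]oxy}-5,7-bis(methoxymethoxy)-6-methyl-2,3-dihydro-4H-chromen-4-one, via aryne 22 (not isolated), via potassium alkoxide 23 (not isolated), via aryl anion 24 (not isolated)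
Conditions: KF, 18-crown-6, THF, 0 °C to rt, slow addition of 8 (moderate excess)
Reagents that add atoms: none
Why: Proposed new method: KF strips silicon from both partners, so aryne 22 (C4a≡C8a) and the proton-free C2 alkoxide 23 are released side by side; 23 adds through oxygen at C8a (O1–C8a), and the C4a aryl anion 24 so formed attacks the lactone carbonyl (C4–C4a), after which acyl substitution opens the dioxanone and its former C6 acetal carbon sheds methoxide to end as the methyl ketone of the O3 ketal. The closest known reaction types are the aryne annulation of salicylate esters to xanthones (heteroatom addition, then intramolecular acyl capture) and the fluoride-mediated O-arylation of aliphatic alcohols by arynes; their combination on an aliphatic beta-oxy ester is not established. Ring C, the only ring formed, closes in a 6-exo-trig mode. No stereocentre is created and no bond to C2 or C3 is made or broken, so the anti (R,R) pair of 20 should appear as the trans-2,3 relationship of 25. Regioselectivity of addition is needed, and the C5 OMOM group beside C4a distorts and polarises the aryne so that oxygen attacks the remote C8a, whereas the opposite sense would lead to a 6,8-dioxygenated 7-methyl chromanone. Acyl capture must also outrun protonation of C4a, which is secured by delivering O1 as a silyl ether in THF (no O–H in the flask) and by using a six-membered lactone, a better acyl acceptor than an open-chain methyl ester.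

Step 15
Reactants: 25 the protected dihydroflavonol
Product: 26 (2R,3R)-2-{3-[(2E)-3,7-dimethylocta-2,6-dien-1-yl]-4-hydroxyphenyl}-3,5,7-trihydroxy-6-methyl-2,3-dihydro-4H-chromen-4-one (target)
Conditions: HCl (1.25 M in MeOH), 30 °C; aq NaHCO3
Reagents that add atoms: none
Why: Acid-catalysed transacetalisation in methanol should remove the three aryl MOM ethers and the alpha-keto ketal as volatile acetals, the trans ketol is configurationally stable in acid, and dilute acid at low temperature is chosen to leave the trisubstituted alkenes unprotonated.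

## Compound list

1 | 2-methylresorcinol | Cc1c(O)cccc1O | starting material
2 | 1,3-bis(methoxymethoxy)-2-methylbenzene | COCOc1cccc(OCOC)c1C | intermediate
3 | 2-[3,5-bis(methoxymethoxy)-4-methylphenyl]-4,4,5,5-tetramethyl-1,3,2-dioxaborolane | COCOc1cc(B2OC(C)(C)C(C)(C)O2)cc(OCOC)c1C | intermediate
4 | 3,5-bis(methoxymethoxy)-4-methylphenol | COCOc1cc(O)cc(OCOC)c1C | intermediate
5 | 2-bromo-3,5-bis(methoxymethoxy)-4-methylphenol | COCOc1cc(O)c(Br)c(OCOC)c1C | intermediate
6 | [2-bromo-3,5-bis(methoxymethoxy)-4-methylphenoxy]trimethylsilane | COCOc1cc(O[Si](C)(C)C)c(Br)c(OCOC)c1C | intermediate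
7 | lithium 3,5-bis(methoxymethoxy)-4-methyl-2-(trimethylsilyl)phenolate | [Li+].[O-]c1cc(OCOC)c(C)c(OCOC)c1[Si](C)(C)C | intermediate
8 | 3,5-bis(methoxymethoxy)-4-methyl-2-(trimethylsilyl)phenyl trifluoromethanesulfonate | COCOc1cc(OS(=O)(=O)C(F)(F)F)c([Si](C)(C)C)c(OCOC)c1C | intermediate
9 | 3-bromo-4-hydroxybenzaldehyde | O=Cc1ccc(O)c(Br)c1 | starting material
10 | 3-bromo-4-(methoxymethoxy)benzaldehyde | COCOc1ccc(C=O)cc1Br | intermediate
11 | 4-(methoxymethoxy)-3-(4,4,5,5-tetramethyl-1,3,2-dioxaborolan-2-yl)benzaldehyde | COCOc1ccc(C=O)cc1B1OC(C)(C)C(C)(C)O1 | intermediate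
12 | geranyl bromide | CC(C)=CCC/C(C)=C/CBr | starting material
13 | 3-[(2E)-3,7-dimethylocta-2,6-dien-1-yl]-4-(methoxymethoxy)benzaldehyde | CC(C)=CCC/C(C)=C/Cc1cc(C=O)ccc1OCOC | intermediate
14 | (S)-3-chloropropane-1,2-diol | ClC[C@@H](O)CO | starting material
15 | butane-2,3-dione | CC(=O)C(C)=O | starting material
16 | (2S,3S,5S)-5-(chloromethyl)-2,3-dimethoxy-2,3-dimethyl-1,4-dioxane | ClC[C@@H]1CO[C@](C)(OC)[C@@](C)(OC)O1 | intermediate
17 | (2S,3S)-2,3-dimethoxy-2,3-dimethyl-5-methylidene-1,4-dioxane | C=C1CO[C@](C)(OC)[C@@](C)(OC)O1 | intermediate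
18 | (5S,6S)-5,6-dimethoxy-5,6-dimethyl-1,4-dioxan-2-one | O=C1CO[C@](C)(OC)[C@@](C)(OC)O1 | intermediate
19 | lithium enolate of 18 | [Li+].[O-]C1=CO[C@](C)(OC)[C@@](C)(OC)O1 | intermediate
20 | (3R,5S,6S)-3-[(R)-{3-geranyl-4-(methoxymethoxy)phenyl}(hydroxy)methyl]-5,6-dimethoxy-5,6-dimethyl-1,4-dioxan-2-one | CC(C)=CCC/C(C)=C/Cc1cc([C@@H](O)[C@H]2O[C@](C)(OC)[C@@](C)(OC)OC2=O)ccc1OCOC | intermediate
21 | O-trimethylsilyl ether of 20 | CC(C)=CCC/C(C)=C/Cc1cc([C@@H](O[Si](C)(C)C)[C@H]2O[C@](C)(OC)[C@@](C)(OC)OC2=O)ccc1OCOC | intermediate
22 | 1,2-didehydro-3,5-bis(methoxymethoxy)-4-methylbenzene (aryne C4a≡C8a) | COCOC1=CC#CC(OCOC)=C1C | intermediate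
23 | potassium alkoxide of 20 | [K+].CC(C)=CCC/C(C)=C/Cc1cc([C@@H]([O-])[C@H]2O[C@](C)(OC)[C@@](C)(OC)OC2=O)ccc1OCOC | intermediate
24 | potassium C4a aryl anion of the O1–C8a adduct | [K+].CC(C)=CCC/C(C)=C/Cc1cc([C@@H](Oc2cc(OCOC)c(C)c(OCOC)[c-]2)[C@H]3O[C@](C)(OC)[C@@](C)(OC)OC3=O)ccc1OCOC | intermediate
25 | (2R,3R)-2-{3-geranyl-4-(methoxymethoxy)phenyl}-3-{[(2S)-2-methoxy-3-oxobutan-2-yl]oxy}-5,7-bis(methoxymethoxy)-6-methyl-2,3-dihydro-4H-chromen-4-one | CC(C)=CCC/C(C)=C/Cc1cc([C@H]2Oc3cc(OCOC)c(C)c(OCOC)c3C(=O)[C@@H]2O[C@](C)(OC)C(C)=O)ccc1OCOC | intermediate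
26 | (2R,3R)-2-(3-geranyl-4-hydroxyphenyl)-3,5,7-trihydroxy-6-methyl-2,3-dihydro-4H-chromen-4-one | CC(C)=CCC/C(C)=C/Cc1cc([C@H]2Oc3cc(O)c(C)c(O)c3C(=O)[C@@H]2O)ccc1O | target

## Step count and risks

Total step count: 15. Longest linear sequence: 7 steps. All three branches have this length: steps 1–5, 14, 15; steps 6–8, 12–15; steps 9–15.

**Step 14 (most likely to fail).**
- *What may go wrong:*
  - Proton transfer to C4a, from adventitious water or from C3–H within the molecule, may occur before acyl capture.
  - The liberated alkoxide may undergo retro-aldol cleavage, with loss of the anti relationship.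
  - The released methoxide may open ring C or epimerise the product.
  - Surplus aryne may undergo an ene reaction with the geranyl chain.
- *Fallback:* it sets out from 20 and 8 and comes back at 25, and it makes the two bonds one after the other by known reactions.
  - The free alcohol 20 is O-arylated by the aryne from 8 (KF, 18-crown-6, THF). This is the O–H insertion of an aliphatic alcohol, in which the aryl anion is simply protonated. It gives the 3,5-bis(methoxymethoxy)-4-methylphenyl ether F1, whose two carbons ortho to O1 are equivalent.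
  - NBS (CH2Cl2, −78 °C) brominates this most electron-rich ring to the ortho-bromo aryl ether F2.
  - n-BuLi (THF, −100 °C) then effects a Parham cyclisation (bromine–lithium exchange, then attack on the lactone carbonyl), which leads to 25.

**Step 15.**
- *What may go wrong:* acid may induce cyclisation of the geranyl chain onto the freed 4'-hydroxyl or within the diene, and the alpha-keto ketal may be lost only slowly.
- *Fallback:* it sets out from 25 and comes back at 26, and it replaces Brønsted-acid solvolysis by a protecting-group exchange.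
  - Et3SiOTf and 2,2'-bipyridyl (CH2Cl2, 0 °C), then water, should convert the aryl MOM ethers directly into triethylsilyl ethers. The mixed ketal should be hydrolysed through its bipyridinium salt. The product is the 5,7,4'-tris(triethylsilyl) ether F3.
  - HF·pyridine buffered with pyridine (THF, 0 °C) then frees the phenols.

**Step 8.**
- *What may go wrong:* allylic transposition in the pi-allyl intermediate (branched product), erosion of the E geometry, and protodeboronation.
- *Fallback:* it sets out from 10 and comes back at 13, and it replaces cross-coupling by aryl-copper allylation.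
  - The aldehyde is masked (ethylene glycol, HC(OEt)3, PPTS cat.) as the bromoaryl dioxolane F4.
  - Bromine–lithium exchange (n-BuLi, THF, −78 °C), CuBr·SMe2 and then 12 give the geranylated dioxolane F5.
  - PPTS in wet acetone releases 13 while the aryl MOM ether stays in place.

## Further compounds

F1 | step 14 | (3R,5S,6S)-3-[(R)-[3,5-bis(methoxymethoxy)-4-methylphenoxy]{3-geranyl-4-(methoxymethoxy)phenyl}methyl]-5,6-dimethoxy-5,6-dimethyl-1,4-dioxan-2-one | CC(C)=CCC/C(C)=C/Cc1cc([C@@H](Oc2cc(OCOC)c(C)c(OCOC)c2)[C@H]3O[C@](C)(OC)[C@@](C)(OC)OC3=O)ccc1OCOC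
F2 | step 14 | (3R,5S,6S)-3-[(R)-[2-bromo-3,5-bis(methoxymethoxy)-4-methylphenoxy]{3-geranyl-4-(methoxymethoxy)phenyl}methyl]-5,6-dimethoxy-5,6-dimethyl-1,4-dioxan-2-one | CC(C)=CCC/C(C)=C/Cc1cc([C@@H](Oc2cc(OCOC)c(C)c(OCOC)c2Br)[C@H]3O[C@](C)(OC)[C@@](C)(OC)OC3=O)ccc1OCOC
F3 | step 15 | (2R,3R)-2-{3-geranyl-4-[(triethylsilyl)oxy]phenyl}-3-hydroxy-6-methyl-5,7-bis[(triethylsilyl)oxy]-2,3-dihydro-4H-chromen-4-one | CC(C)=CCC/C(C)=C/Cc1cc([C@H]2Oc3cc(O[Si](CC)(CC)CC)c(C)c(O[Si](CC)(CC)CC)c3C(=O)[C@@H]2O)ccc1O[Si](CC)(CC)CC
F4 | step 8 | 2-[3-bromo-4-(methoxymethoxy)phenyl]-1,3-dioxolane | COCOc1ccc(C2OCCO2)cc1Br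
F5 | step 8 | 2-{3-[(2E)-3,7-dimethylocta-2,6-dien-1-yl]-4-(methoxymethoxy)phenyl}-1,3-dioxolane | CC(C)=CCC/C(C)=C/Cc1cc(C2OCCO2)ccc1OCOC
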